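**Plan**
1. Retrosynthesis: remove the three O‑methyl groups and the two aryl–CHO bonds, return C3 to a ketone and C1–C2 to an alkene, then cut C4–C9′ (silyl dienol ether + Cr(CO)3‑bound benzylic cation), C4–C5 (key cut), C2–C3 (alkynyl Grignard + enal), C1=C5 (metathesis), C1–C10 (vinyllithium + methyl ketone) and the ring alkene of (R)‑limonene (ozonolysis).
2. Enabling feature: cyclopentane carbons C3, C4 and C5 (C5 is the ring fusion beside quaternary C4) are a latent cyclopent‑2‑enone; a but‑2‑ynyl pivalate on C1 of a C1=C5 cycloheptene holds exactly these atoms and closes C4–C5 while the ester supplies the C3 oxygen.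
3. Forward order: limonene → open chain → seven‑membered ring (metathesis) → five‑membered ring (gold step) → aryl branch joined at C4 → enone reduction, C3 deoxygenation, double formylation, O‑demethylation.
4. Stereochemistry: C7 from (R)‑limonene; C10 is not controlled in the ketone addition and the epimers are separated as ring diols (step 4); C2 by CBS reduction, relayed to C5 in the gold step; C4 by attack anti to C6; C9′ by CBS reduction of the aryl ketone and net retention at the Cr‑bound cation; C1 by protonation in the dissolving‑metal reduction.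

Key step: step 11

Remark (numbering): guaiane numbering is used for the bicyclic compounds: C1–C5 cyclopentane, C1/C5–C10 cycloheptane, C11(=C12)–C13 isopropenyl on C7, C14 methyl on C10, C15 methyl on C4; C9′ is the benzylic carbon; β is the face of H1.
Remark (assumption): the new C4–C5 bond is taken to form on the alkene face opposite the departing C2–O bond, which calls for the (R) ester 15; if the sense were the reverse, (R)‑Me‑CBS in step 9 would supply the other carbinol.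
Remark (descriptors): the CIP label of C9′ reads S while C3 is a carbonyl and R afterwards; the spatial arrangement does not change.

**Route**

Step 1
Reactants: 1 (R)‑limonene
Product: 3 (3R)‑6‑oxo‑3‑(prop‑1‑en‑2‑yl)heptanal, via limonene 1,2‑ozonide 2 (not isolated)
Conditions: O3 (1 equiv), CH2Cl2, −78 °C; then Me2S, −78 °C → rt
Reagents that add atoms: ozone, [O-][O+]=O
Why: Ozonolysis with reductive work‑up; ozone attacks the electron‑rich trisubstituted ring alkene much faster than the 1,1‑disubstituted isopropenyl group, so one equivalent should open only the ring and leave the C7 stereocenter (β to the new aldehyde) untouched.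

Step 2
Reactants: 3 (3R)‑6‑oxo‑3‑(prop‑1‑en‑2‑yl)heptanal
Product: 4 (5R)‑5‑(prop‑1‑en‑2‑yl)oct‑7‑en‑2‑one
Conditions: Ph3PCH3Br, KN(SiMe3)2, THF, 0 °C; then 3, −78 → 0 °C
Reagents that add atoms: methyltriphenylphosphonium bromide, C[P+](c1ccccc1)(c1ccccc1)c1ccccc1.[Br-]
Why: Wittig methylenation; a salt‑free unstabilised ylide used in slight deficit at low temperature should take the aldehyde far faster than the methyl ketone.

Step 3
Reactants: 4 (5R)‑5‑(prop‑1‑en‑2‑yl)oct‑7‑en‑2‑one; 5 2‑bromoprop‑2‑en‑1‑ol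
Product: 7 (6R)‑3‑methyl‑2‑methylidene‑6‑(prop‑1‑en‑2‑yl)non‑8‑ene‑1,3‑diol (both C3 epimers; C3 is C10 of the target), via lithium 2‑lithioprop‑2‑en‑1‑olate 6 (not isolated)
Conditions: 5, t‑BuLi (3 equiv), Et2O, −78 → 0 °C; then 4, −78 °C → rt; aq NH4Cl
Reagents that add atoms: none
Why: Bromine–lithium exchange followed by 1,2‑addition of the vinyllithium to the methyl ketone forms the C1–C10 bond; the only stereocenter (C7) is three bonds away and gives no facial bias, so both C10 epimers are expected and are separated after ring closure.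

Step 4
Reactants: 7 (6R)‑3‑methyl‑2‑methylidene‑6‑(prop‑1‑en‑2‑yl)non‑8‑ene‑1,3‑diol
Product: 8 (1R,5R)‑2‑(hydroxymethyl)‑1‑methyl‑5‑(prop‑1‑en‑2‑yl)cyclohept‑2‑en‑1‑ol
Conditions: second‑generation Grubbs catalyst (5 mol %), CH2Cl2 (5 mM), 40 °C; chromatography
Reagents that add atoms: none
Why: Ring‑closing metathesis; the ruthenium carbene loads at the monosubstituted C5 alkene and can close only onto the allylic 1,1‑disubstituted alkene to give the trisubstituted cycloheptene (closure onto the isopropenyl group would need a cyclobutene), and the two ring diastereomers should separate on silica, the isomer with the C10 methyl cis to the isopropenyl group (to be assigned by NOE) being carried on.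

Step 5
Reactants: 8 (1R,5R)‑2‑(hydroxymethyl)‑1‑methyl‑5‑(prop‑1‑en‑2‑yl)cyclohept‑2‑en‑1‑ol
Product: 9 (4R,7R)‑7‑hydroxy‑7‑methyl‑4‑(prop‑1‑en‑2‑yl)cyclohept‑1‑ene‑1‑carbaldehyde
Conditions: MnO2, CH2Cl2, rt
Reagents that add atoms: none
Why: Allylic oxidation with MnO2 takes only the primary allylic alcohol, since the tertiary alcohol has no carbinol hydrogen.

Step 6
Reactants: 9 (4R,7R)‑7‑hydroxy‑7‑methyl‑4‑(prop‑1‑en‑2‑yl)cyclohept‑1‑ene‑1‑carbaldehyde
Product: 10 (4R,7R)‑7‑methyl‑4‑(prop‑1‑en‑2‑yl)‑7‑(triethylsilyloxy)cyclohept‑1‑ene‑1‑carbaldehyde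
Conditions: TESOTf, 2,6‑lutidine, CH2Cl2, −78 → 0 °C
Reagents that add atoms: triethylsilyl trifluoromethanesulfonate, CC[Si](CC)(CC)OS(=O)(=O)C(F)(F)F
Why: Silylation of a hindered tertiary alcohol with a silyl triflate and a hindered base; the ether keeps the C10 oxygen from adding to the gold‑activated alkyne in step 11 and survives the steps in between.

Step 7
Reactants: 10 (4R,7R)‑7‑methyl‑4‑(prop‑1‑en‑2‑yl)‑7‑(triethylsilyloxy)cyclohept‑1‑ene‑1‑carbaldehyde; 11 1‑propynylmagnesium bromide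
Product: 12 1‑[(4R,7R)‑7‑methyl‑4‑(prop‑1‑en‑2‑yl)‑7‑(triethylsilyloxy)cyclohept‑1‑en‑1‑yl]but‑2‑yn‑1‑ol (both carbinol epimers)
Conditions: 11, THF, −78 → 0 °C; aq NH4Cl
Reagents that add atoms: none
Why: 1,2‑Addition of an alkynyl Grignard reagent to the α‑branched enal forms the C2–C3 bond; the carbinol configuration is left open because step 8 erases it.

Step 8
Reactants: 12 1‑[(4R,7R)‑7‑methyl‑4‑(prop‑1‑en‑2‑yl)‑7‑(triethylsilyloxy)cyclohept‑1‑en‑1‑yl]but‑2‑yn‑1‑ol
Product: 13 1‑[(4R,7R)‑7‑methyl‑4‑(prop‑1‑en‑2‑yl)‑7‑(triethylsilyloxy)cyclohept‑1‑en‑1‑yl]but‑2‑yn‑1‑one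
Conditions: MnO2, CH2Cl2, rt
Reagents that add atoms: none
Why: MnO2 oxidation of a doubly activated (allylic and propargylic) secondary alcohol gives the cross‑conjugated ynone without touching the silyl ether or the alkenes.

Step 9
Reactants: 13 1‑[(4R,7R)‑7‑methyl‑4‑(prop‑1‑en‑2‑yl)‑7‑(triethylsilyloxy)cyclohept‑1‑en‑1‑yl]but‑2‑yn‑1‑one
Product: 14 (1R)‑1‑[(4R,7R)‑7‑methyl‑4‑(prop‑1‑en‑2‑yl)‑7‑(triethylsilyloxy)cyclohept‑1‑en‑1‑yl]but‑2‑yn‑1‑ol
Conditions: (S)‑Me‑CBS oxazaborolidine (0.5 equiv), catecholborane, CH2Cl2, −78 °C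
Reagents that add atoms: none
Why: Corey–Bakshi–Shibata reduction; the rod‑like propynyl group acts as the small and the α‑branched cycloheptenyl group as the large substituent, so the (S)‑catalyst should deliver hydride under reagent control to give the (R)‑carbinol at C2.

Step 10
Reactants: 14 (1R)‑1‑[(4R,7R)‑7‑methyl‑4‑(prop‑1‑en‑2‑yl)‑7‑(triethylsilyloxy)cyclohept‑1‑en‑1‑yl]but‑2‑yn‑1‑ol
Product: 15 (1R)‑1‑[(4R,7R)‑7‑methyl‑4‑(prop‑1‑en‑2‑yl)‑7‑(triethylsilyloxy)cyclohept‑1‑en‑1‑yl]but‑2‑yn‑1‑yl 2,2‑dimethylpropanoate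
Conditions: PivCl, Et3N, DMAP (cat.), CH2Cl2, 0 °C → rt
Reagents that add atoms: pivaloyl chloride, CC(C)(C)C(Cl)=O
Why: DMAP‑catalysed acylation of the secondary alcohol with retention at C2; the pivalate is chosen because it migrates cleanly and resists ionisation at the doubly activated carbinol carbon.

Step 11
Reactants: 15 (1R)‑1‑[(4R,7R)‑7‑methyl‑4‑(prop‑1‑en‑2‑yl)‑7‑(triethylsilyloxy)cyclohept‑1‑en‑1‑yl]but‑2‑yn‑1‑yl 2,2‑dimethylpropanoate
Product: 17 (4R,5R,7R,10R)‑10‑(triethylsilyloxy)guaia‑1,11‑dien‑3‑one (the 4‑epimer serves equally), via dienyl pivalate 16 (not isolated)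
Conditions: Ph3PAuCl (5 mol %), AgSbF6 (5 mol %), MeCN containing H2O (2 equiv), −20 °C → rt
Reagents that add atoms: none
Why: Monovalent gold (Ph3PAu+) binds the alkyne, the pivalate carbonyl oxygen adds to C3 and the C2–O bond breaks (1,2‑acyloxy shift), leaving a vinylgold‑substituted pentadienyl cation (C5=C1–C2=C3(OPiv)–C4[Au]) that closes the C4–C5 bond; loss of gold gives dienyl pivalate 16, which water hydrolyses to enone 17 and pivalic acid. The closest known reaction type is the gold‑catalysed Rautenstrauch rearrangement of 1‑ethynyl‑2‑propenyl pivalates to cyclopent‑2‑enones, for which cyclic trisubstituted alkenes are documented substrates. The five‑membered ring closes by a cationic 4π electrocyclic (Nazarov‑like) closure of this 1‑aurapentadienyl unit, the ring‑alkene carbon C5 bonding to the alkyne terminus C4. C5 is the one new stereocenter that matters and is controlled by the C2 carbinol: the cation is helical for as long as it remembers C2, and bonding on the alkene face opposite the departing C2–O bond (the β face for the (R) ester) puts H5 on the α face, while C4 forms as an epimeric mixture that is enolised in step 16. The step needs 1,2‑ rather than 1,3‑acyloxy migration, and ring closure and hydrolysis faster than helix inversion or a 1,5‑hydrogen shift in 16; the pivalate ester, the cationic phosphine–gold catalyst, low temperature and wet acetonitrile are chosen for this, and the silyl ether keeps the C10 oxygen from adding to the alkyne.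

Step 12
Reactants: 18 1,3,5‑trimethoxybenzene; 19 3‑methylbutanoyl chloride
Product: 20 3‑methyl‑1‑(2,4,6‑trimethoxyphenyl)butan‑1‑one
Conditions: 19, AlCl3, CH2Cl2, 0 °C
Reagents that add atoms: none
Why: Friedel–Crafts acylation of the symmetrical, strongly activated arene, run cold and briefly to avoid ortho O‑demethylation; the acyl group deactivates the ring against a second acylation.

Step 13
Reactants: 20 3‑methyl‑1‑(2,4,6‑trimethoxyphenyl)butan‑1‑one
Product: 21 (1S)‑3‑methyl‑1‑(2,4,6‑trimethoxyphenyl)butan‑1‑ol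
Conditions: (R)‑Me‑CBS oxazaborolidine (20 mol %), BH3·SMe2, THF, 0 °C → rt
Reagents that add atoms: none
Why: Corey–Bakshi–Shibata reduction; the di‑ortho‑substituted aryl group is the large and the isobutyl group the small substituent, so the (R)‑catalyst should give the (S)‑carbinol, which fixes C9′.

Step 14
Reactants: 21 (1S)‑3‑methyl‑1‑(2,4,6‑trimethoxyphenyl)butan‑1‑ol
Product: 22 tricarbonyl[η6‑(1S)‑3‑methyl‑1‑(2,4,6‑trimethoxyphenyl)butan‑1‑ol]chromium
Conditions: (η6‑naphthalene)Cr(CO)3, THF, 70 °C, dark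
Reagents that add atoms: (η6‑naphthalene)tricarbonylchromium, c1ccc2ccccc2c1.[Cr].[C-]#[O+].[C-]#[O+].[C-]#[O+]
Why: Arene exchange from the labile naphthalene complex moves the Cr(CO)3 unit to the more electron‑rich ring under neutral conditions that do not ionise the benzylic alcohol; the two arene faces are interchanged by rotation about the aryl–C9′ bond, so a single complex forms.

Step 15
Reactants: 22 tricarbonyl[η6‑(1S)‑3‑methyl‑1‑(2,4,6‑trimethoxyphenyl)butan‑1‑ol]chromium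
Product: 23 tricarbonyl[η6‑(1S)‑3‑methyl‑1‑(2,4,6‑trimethoxyphenyl)butyl acetate]chromium
Conditions: Ac2O, pyridine, DMAP (cat.), CH2Cl2, 0 °C
Reagents that add atoms: acetic anhydride, CC(=O)OC(C)=O
Why: O‑Acylation with retention at C9′; the electron‑withdrawing Cr(CO)3 unit keeps the otherwise very labile trimethoxybenzylic acetate from ionising until a Lewis acid is added.

Step 16
Reactants: 17 (4R,5R,7R,10R)‑10‑(triethylsilyloxy)guaia‑1,11‑dien‑3‑one; 23 tricarbonyl[η6‑(1S)‑3‑methyl‑1‑(2,4,6‑trimethoxyphenyl)butyl acetate]chromium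
Product: 26 (4S,5S,7R,10R)‑4‑[(1S)‑3‑methyl‑1‑(2,4,6‑trimethoxyphenyl)butyl]‑10‑(triethylsilyloxy)guaia‑1,11‑dien‑3‑one, via silyl dienol ether 24 (not isolated), via Cr(CO)3 complex of the coupled enone 25 (not isolated)
Conditions: LiN(i‑Pr)2, THF, −78 °C; TMSCl; pentane, filter, concentrate below 0 °C; then 23, BF3·OEt2, CH2Cl2, −78 → −30 °C; then air, hν, Et2O, rt
Reagents that add atoms: none
Why: Kinetic α′‑deprotonation of the enone and O‑silylation give the cross‑conjugated silyl dienol ether 24, whose C4 adds (Mukaiyama‑type SN1 alkylation) to the Cr(CO)3‑stabilised benzylic cation released from 23, with C4 set by attack on the face anti to C6 (α face, methyl left β) and C9′ set by net retention (the acetate leaves anti to chromium and the nucleophile enters anti to chromium), before photo‑oxidative decomplexation frees the arene.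

Step 17
Reactants: 26 (4S,5S,7R,10R)‑4‑[(1S)‑3‑methyl‑1‑(2,4,6‑trimethoxyphenyl)butyl]‑10‑(triethylsilyloxy)guaia‑1,11‑dien‑3‑one
Product: 27 (4S,5S,7R,10R)‑10‑hydroxy‑4‑[(1S)‑3‑methyl‑1‑(2,4,6‑trimethoxyphenyl)butyl]guaia‑1,11‑dien‑3‑one
Conditions: Bu4NF, THF, 0 °C → rt
Reagents that add atoms: none
Why: Fluoride cleavage of the triethylsilyl ether; the hydroxyl is freed before the reduction because a silyloxy group next to the C1 carbanion of step 18 could be expelled, whereas an alkoxide is not.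

Step 18
Reactants: 27 (4S,5S,7R,10R)‑10‑hydroxy‑4‑[(1S)‑3‑methyl‑1‑(2,4,6‑trimethoxyphenyl)butyl]guaia‑1,11‑dien‑3‑one
Product: 28 (1R,4S,5S,7R,10R)‑10‑hydroxy‑4‑[(1S)‑3‑methyl‑1‑(2,4,6‑trimethoxyphenyl)butyl]guai‑11‑en‑3‑one
Conditions: Li (3 equiv), NH3/THF, −78 °C, 10 min; solid NH4Cl
Reagents that add atoms: none
Why: Dissolving‑metal (Birch‑type) reduction of the enone; C1 should be protonated on the β face, the side of the C10 oxygen and away from the bulky α branch on C4, which gives the trans ring fusion (H1 β), while the isolated alkene and the electron‑rich arene are not reduced at −78 °C with a small excess of lithium.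

Step 19
Reactants: 28 (1R,4S,5S,7R,10R)‑10‑hydroxy‑4‑[(1S)‑3‑methyl‑1‑(2,4,6‑trimethoxyphenyl)butyl]guai‑11‑en‑3‑one
Product: 30 (1R,4S,5S,7R,10R)‑4‑[(1R)‑3‑methyl‑1‑(2,4,6‑trimethoxyphenyl)butyl]guai‑11‑en‑10‑ol, via C3 hydrazone 29 (not isolated)
Conditions: N2H4·H2O, KOH, diethylene glycol, 130 °C, then 200 °C
Reagents that add atoms: none
Why: Wolff–Kishner reduction (Huang‑Minlon modification) through hydrazone 29 removes the hindered C3 carbonyl; no stereocenter is at risk because C4 is quaternary and C1 and C5 are not α to the carbonyl.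

Step 20
Reactants: 30 (1R,4S,5S,7R,10R)‑4‑[(1R)‑3‑methyl‑1‑(2,4,6‑trimethoxyphenyl)butyl]guai‑11‑en‑10‑ol
Product: 32 5‑{(1R)‑1‑[(1R,4S,5S,7R,10R)‑10‑hydroxyguai‑11‑en‑4‑yl]‑3‑methylbutyl}‑2,4,6‑trimethoxybenzene‑1,3‑dicarbaldehyde, via lithium α‑amino alkoxide 31 (not isolated)
Conditions: n‑BuLi, TMEDA, THF, 0 °C; DMF, −78 → 0 °C; then n‑BuLi, 0 °C; DMF, −78 °C → rt; aq NH4Cl
Reagents that add atoms: N,N‑dimethylformamide, CN(C)C=O
Why: Directed ortho‑lithiation at the ring positions flanked by two methoxy groups and formylation with DMF, run twice in one flask; the first adduct persists as lithium α‑amino alkoxide 31 and so protects the first formyl group during the second lithiation.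

Step 21
Reactants: 32 5‑{(1R)‑1‑[(1R,4S,5S,7R,10R)‑10‑hydroxyguai‑11‑en‑4‑yl]‑3‑methylbutyl}‑2,4,6‑trimethoxybenzene‑1,3‑dicarbaldehyde
Product: 33 5‑{(1R)‑1‑[(1R,4S,5S,7R,10R)‑10‑hydroxyguai‑11‑en‑4‑yl]‑3‑methylbutyl}‑2,4,6‑trihydroxybenzene‑1,3‑dicarbaldehyde (CNP0594576.1)
Conditions: 4‑MeC6H4SLi, HMPA, toluene, 110 °C; aq NH4Cl then dilute HCl to pH 4
Reagents that add atoms: none
Why: Nucleophilic (SN2) O‑demethylation by an arenethiolate; every methoxy group is ortho or para to a formyl group, so each phenoxide is a good leaving group, and the tertiary alcohol, the aldehydes and the isopropenyl group tolerate the non‑acidic medium.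

**Compound list**
1 | (R)‑limonene | CC1=CC[C@@H](CC1)C(C)=C | starting material
2 | limonene 1,2‑ozonide (4R; mixture at the trioxolane carbons; not isolated) | CC12CC[C@@H](C(C)=C)CC(O1)OO2 | intermediate
3 | (3R)‑6‑oxo‑3‑(prop‑1‑en‑2‑yl)heptanal | CC(=C)[C@@H](CC=O)CCC(C)=O | intermediate
4 | (5R)‑5‑(prop‑1‑en‑2‑yl)oct‑7‑en‑2‑one | CC(=C)[C@@H](CC=C)CCC(C)=O | intermediate
5 | 2‑bromoprop‑2‑en‑1‑ol | OCC(Br)=C | starting material
6 | lithium 2‑lithioprop‑2‑en‑1‑olate (not isolated) | [Li]OCC([Li])=C | intermediate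
7 | (6R)‑3‑methyl‑2‑methylidene‑6‑(prop‑1‑en‑2‑yl)non‑8‑ene‑1,3‑diol, both C3 epimers | OCC(=C)C(C)(O)CC[C@H](CC=C)C(C)=C | intermediate
8 | (1R,5R)‑2‑(hydroxymethyl)‑1‑methyl‑5‑(prop‑1‑en‑2‑yl)cyclohept‑2‑en‑1‑ol | C=C(C)[C@@H]1CC[C@@](C)(O)C(CO)=CC1 | intermediate
9 | (4R,7R)‑7‑hydroxy‑7‑methyl‑4‑(prop‑1‑en‑2‑yl)cyclohept‑1‑ene‑1‑carbaldehyde | C=C(C)[C@@H]1CC[C@@](C)(O)C(C=O)=CC1 | intermediate
10 | (4R,7R)‑7‑methyl‑4‑(prop‑1‑en‑2‑yl)‑7‑(triethylsilyloxy)cyclohept‑1‑ene‑1‑carbaldehyde | C=C(C)[C@@H]1CC[C@@](C)(O[Si](CC)(CC)CC)C(C=O)=CC1 | intermediate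
11 | 1‑propynylmagnesium bromide | CC#C[Mg]Br | starting material
12 | 1‑[(4R,7R)‑7‑methyl‑4‑(prop‑1‑en‑2‑yl)‑7‑(triethylsilyloxy)cyclohept‑1‑en‑1‑yl]but‑2‑yn‑1‑ol, both carbinol epimers | C=C(C)[C@@H]1CC[C@@](C)(O[Si](CC)(CC)CC)C(C(O)C#CC)=CC1 | intermediate
13 | 1‑[(4R,7R)‑7‑methyl‑4‑(prop‑1‑en‑2‑yl)‑7‑(triethylsilyloxy)cyclohept‑1‑en‑1‑yl]but‑2‑yn‑1‑one | C=C(C)[C@@H]1CC[C@@](C)(O[Si](CC)(CC)CC)C(C(=O)C#CC)=CC1 | intermediate
14 | (1R)‑1‑[(4R,7R)‑7‑methyl‑4‑(prop‑1‑en‑2‑yl)‑7‑(triethylsilyloxy)cyclohept‑1‑en‑1‑yl]but‑2‑yn‑1‑ol | C=C(C)[C@@H]1CC[C@@](C)(O[Si](CC)(CC)CC)C([C@H](O)C#CC)=CC1 | intermediate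
15 | (1R)‑1‑[(4R,7R)‑7‑methyl‑4‑(prop‑1‑en‑2‑yl)‑7‑(triethylsilyloxy)cyclohept‑1‑en‑1‑yl]but‑2‑yn‑1‑yl 2,2‑dimethylpropanoate | C=C(C)[C@@H]1CC[C@@](C)(O[Si](CC)(CC)CC)C([C@H](OC(=O)C(C)(C)C)C#CC)=CC1 | intermediate
16 | (5R,7R,10R)‑10‑(triethylsilyloxy)guaia‑1,3,11‑trien‑3‑yl pivalate (not isolated) | C=C(C)[C@@H]1CC[C@@](C)(O[Si](CC)(CC)CC)C2=CC(OC(=O)C(C)(C)C)=C(C)[C@H]2C1 | intermediate
17 | (4R,5R,7R,10R)‑10‑(triethylsilyloxy)guaia‑1,11‑dien‑3‑one | C=C(C)[C@@H]1CC[C@@](C)(O[Si](CC)(CC)CC)C2=CC(=O)[C@H](C)[C@H]2C1 | intermediate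
18 | 1,3,5‑trimethoxybenzene | COc1cc(OC)cc(OC)c1 | starting material
19 | 3‑methylbutanoyl chloride | CC(C)CC(Cl)=O | starting material
20 | 3‑methyl‑1‑(2,4,6‑trimethoxyphenyl)butan‑1‑one | COc1cc(OC)c(C(=O)CC(C)C)c(OC)c1 | intermediate
21 | (1S)‑3‑methyl‑1‑(2,4,6‑trimethoxyphenyl)butan‑1‑ol | O[C@@H](CC(C)C)c1c(OC)cc(OC)cc1OC | intermediate
22 | tricarbonyl[η6‑(1S)‑3‑methyl‑1‑(2,4,6‑trimethoxyphenyl)butan‑1‑ol]chromium | O[C@@H](CC(C)C)c1c(OC)cc(OC)cc1OC.[Cr].[C-]#[O+].[C-]#[O+].[C-]#[O+] | intermediate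
23 | tricarbonyl[η6‑(1S)‑3‑methyl‑1‑(2,4,6‑trimethoxyphenyl)butyl acetate]chromium | CC(=O)O[C@@H](CC(C)C)c1c(OC)cc(OC)cc1OC.[Cr].[C-]#[O+].[C-]#[O+].[C-]#[O+] | intermediate
24 | (5R,7R,10R)‑10‑(triethylsilyloxy)‑3‑(trimethylsilyloxy)guaia‑1,3,11‑triene (not isolated) | C=C(C)[C@@H]1CC[C@@](C)(O[Si](CC)(CC)CC)C2=CC(O[Si](C)(C)C)=C(C)[C@H]2C1 | intermediate
25 | Cr(CO)3 complex (η6 at the trimethoxyphenyl ring) of 26 (not isolated) | C=C(C)[C@@H]1CC[C@@](C)(O[Si](CC)(CC)CC)C2=CC(=O)[C@](C)([C@@H](CC(C)C)c3c(OC)cc(OC)cc3OC)[C@H]2C1.[Cr].[C-]#[O+].[C-]#[O+].[C-]#[O+] | intermediate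
26 | (4S,5S,7R,10R)‑4‑[(1S)‑3‑methyl‑1‑(2,4,6‑trimethoxyphenyl)butyl]‑10‑(triethylsilyloxy)guaia‑1,11‑dien‑3‑one | C=C(C)[C@@H]1CC[C@@](C)(O[Si](CC)(CC)CC)C2=CC(=O)[C@](C)([C@@H](CC(C)C)c3c(OC)cc(OC)cc3OC)[C@H]2C1 | intermediate
27 | (4S,5S,7R,10R)‑10‑hydroxy‑4‑[(1S)‑3‑methyl‑1‑(2,4,6‑trimethoxyphenyl)butyl]guaia‑1,11‑dien‑3‑one | C=C(C)[C@@H]1CC[C@@](C)(O)C2=CC(=O)[C@](C)([C@@H](CC(C)C)c3c(OC)cc(OC)cc3OC)[C@H]2C1 | intermediate
28 | (1R,4S,5S,7R,10R)‑10‑hydroxy‑4‑[(1S)‑3‑methyl‑1‑(2,4,6‑trimethoxyphenyl)butyl]guai‑11‑en‑3‑one | C=C(C)[C@@H]1CC[C@@](C)(O)[C@@H]2CC(=O)[C@](C)([C@@H](CC(C)C)c3c(OC)cc(OC)cc3OC)[C@H]2C1 | intermediate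
29 | C3 hydrazone of 28 (not isolated) | C=C(C)[C@@H]1CC[C@@](C)(O)[C@@H]2CC(=NN)[C@](C)([C@@H](CC(C)C)c3c(OC)cc(OC)cc3OC)[C@H]2C1 | intermediate
30 | (1R,4S,5S,7R,10R)‑4‑[(1R)‑3‑methyl‑1‑(2,4,6‑trimethoxyphenyl)butyl]guai‑11‑en‑10‑ol | C=C(C)[C@@H]1CC[C@@](C)(O)[C@@H]2CC[C@](C)([C@@H](CC(C)C)c3c(OC)cc(OC)cc3OC)[C@H]2C1 | intermediate
31 | dilithium salt: C10 alkoxide and aryl‑CH(OLi)NMe2 adduct of the monoformylated arene (not isolated) | C=C(C)[C@@H]1CC[C@@](C)(O[Li])[C@@H]2CC[C@](C)([C@@H](CC(C)C)c3c(OC)cc(OC)c(C(O[Li])N(C)C)c3OC)[C@H]2C1 | intermediate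
32 | 5‑{(1R)‑1‑[(1R,4S,5S,7R,10R)‑10‑hydroxyguai‑11‑en‑4‑yl]‑3‑methylbutyl}‑2,4,6‑trimethoxybenzene‑1,3‑dicarbaldehyde | C=C(C)[C@@H]1CC[C@@](C)(O)[C@@H]2CC[C@](C)([C@@H](CC(C)C)c3c(OC)c(C=O)c(OC)c(C=O)c3OC)[C@H]2C1 | intermediate
33 | 5‑{(1R)‑1‑[(1R,4S,5S,7R,10R)‑10‑hydroxyguai‑11‑en‑4‑yl]‑3‑methylbutyl}‑2,4,6‑trihydroxybenzene‑1,3‑dicarbaldehyde (CNP0594576.1) | C=C(C)[C@@H]1CC[C@@](C)(O)[C@@H]2CC[C@](C)([C@@H](CC(C)C)c3c(O)c(C=O)c(O)c(C=O)c3O)[C@H]2C1 | target

**Counts**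
Total steps: 21. Longest linear sequence: 17 (steps 1–11 and 16–21, from (R)‑limonene); the aryl branch (steps 12–15) joins at step 16.

**Three steps most likely to fail**

Step 16 (C4–C9′ bond). What may go wrong:
- a 1,5‑hydrogen shift in the cyclopentadienyl silyl ether before it is consumed, which would erase C5 and move the diene;
- γ‑ instead of α′‑deprotonation of the enone;
- ionisation of the acetate outside chromium control, or rotation in the cation, with loss of C9′ integrity;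
- slow bond formation at a fully substituted carbon, and loss of the triethylsilyl ether to BF3 (harmless, since step 17 removes it anyway).

Fallback: the order of events is changed so that the nucleophile is a saturated‑ring silyl enol ether that cannot undergo sigmatropic hydrogen shifts and can be purified. It sets out from 17. Bu4NF in THF should give 10‑hydroxyguaia‑1,11‑dien‑3‑one F1. Li in NH3/THF at −78 °C should reduce it to the trans‑fused 10‑hydroxyguai‑11‑en‑3‑one F2. TMSCl/NaI/Et3N in MeCN (equilibrating conditions) should give the more substituted Δ3 enol ether together with the C10 trimethylsilyl ether, 3,10‑bis(trimethylsilyloxy)guaia‑3,11‑diene F3. F3 with 23 and BF3·OEt2 in CH2Cl2 at −78 °C should give the Cr(CO)3 complex of the coupled ketone 10‑trimethylsilyl ether F4, again by attack anti to C6 and with retention at C9′. Air and light, then dilute HCl in THF, free the arene and the tertiary alcohol. The route is rejoined at 28, and steps 17 and 18 fall away.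

Step 11 (key step). What may go wrong:
- 1,3‑acyloxy migration of the internal‑alkyne ester to an allenyl pivalate competing with the 1,2‑shift;
- incomplete transfer of chirality from C2 to C5;
- a hydrogen shift in 16 before hydrolysis.

Fallback: the same cyclisation is run on the terminal alkyne, the parent substrate class of this rearrangement, and the C4 methyl is added afterwards by enolate alkylation. It sets out from 10. Ethynylmagnesium bromide in THF should give the ethynyl carbinols F5. MnO2 gives the ethynyl ketone F6. (S)‑Me‑CBS oxazaborolidine with catecholborane gives the (R)‑carbinol F7. PivCl/Et3N/DMAP gives the pivalate F8. Ph3PAuCl/AgSbF6 in wet MeCN at −20 °C should give, through the dienyl pivalate F9, the 15‑nor enone F10. LiN(i‑Pr)2 in THF at −78 °C followed by iodomethane methylates the α′ position. The route is rejoined at 17.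

Step 18 (H1). What may go wrong:
- protonation of C1 from the α face, giving the cis ring fusion;
- reductive loss of the C10 oxygen from the β‑carbanion;
- over‑reduction of the ketone or of the arene.

Fallback: electron transfer and protonation are replaced by conjugate hydride transfer. It sets out from 27. [(Ph3P)CuH]6 in wet toluene at rt should deliver hydride to C1 from the less hindered β face (the α face carries the C4 branch) and leave the isolated alkene, the arene and the free alcohol alone. The copper enolate is protonated by the water present, so the route is rejoined directly at 28 and no new compound arises.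

**Further compounds**
F1 | step 16 | (4R,5R,7R,10R)‑10‑hydroxyguaia‑1,11‑dien‑3‑one | C=C(C)[C@@H]1CC[C@@](C)(O)C2=CC(=O)[C@H](C)[C@H]2C1
F2 | step 16 | (1R,4R,5S,7R,10R)‑10‑hydroxyguai‑11‑en‑3‑one | C=C(C)[C@@H]1CC[C@@](C)(O)[C@@H]2CC(=O)[C@H](C)[C@H]2C1
F3 | step 16 | 3,10‑bis(trimethylsilyloxy)guaia‑3,11‑diene (1β‑H, 5α‑H) | C=C(C)[C@@H]1CC[C@@](C)(O[Si](C)(C)C)[C@@H]2CC(O[Si](C)(C)C)=C(C)[C@H]2C1
F4 | step 16 | Cr(CO)3 complex of the 10‑trimethylsilyl ether of 28 | C=C(C)[C@@H]1CC[C@@](C)(O[Si](C)(C)C)[C@@H]2CC(=O)[C@](C)([C@@H](CC(C)C)c3c(OC)cc(OC)cc3OC)[C@H]2C1.[Cr].[C-]#[O+].[C-]#[O+].[C-]#[O+]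
F5 | step 11 | 1‑[(4R,7R)‑7‑methyl‑4‑(prop‑1‑en‑2‑yl)‑7‑(triethylsilyloxy)cyclohept‑1‑en‑1‑yl]prop‑2‑yn‑1‑ol, both carbinol epimers | C=C(C)[C@@H]1CC[C@@](C)(O[Si](CC)(CC)CC)C(C(O)C#C)=CC1
F6 | step 11 | 1‑[(4R,7R)‑7‑methyl‑4‑(prop‑1‑en‑2‑yl)‑7‑(triethylsilyloxy)cyclohept‑1‑en‑1‑yl]prop‑2‑yn‑1‑one | C=C(C)[C@@H]1CC[C@@](C)(O[Si](CC)(CC)CC)C(C(=O)C#C)=CC1
F7 | step 11 | (1R)‑1‑[(4R,7R)‑7‑methyl‑4‑(prop‑1‑en‑2‑yl)‑7‑(triethylsilyloxy)cyclohept‑1‑en‑1‑yl]prop‑2‑yn‑1‑ol | C=C(C)[C@@H]1CC[C@@](C)(O[Si](CC)(CC)CC)C([C@H](O)C#C)=CC1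
F8 | step 11 | (1R)‑1‑[(4R,7R)‑7‑methyl‑4‑(prop‑1‑en‑2‑yl)‑7‑(triethylsilyloxy)cyclohept‑1‑en‑1‑yl]prop‑2‑yn‑1‑yl 2,2‑dimethylpropanoate | C=C(C)[C@@H]1CC[C@@](C)(O[Si](CC)(CC)CC)C([C@H](OC(=O)C(C)(C)C)C#C)=CC1
F9 | step 11 | (5R,7R,10R)‑10‑(triethylsilyloxy)‑15‑norguaia‑1,3,11‑trien‑3‑yl pivalate (not isolated) | C=C(C)[C@@H]1CC[C@@](C)(O[Si](CC)(CC)CC)C2=CC(OC(=O)C(C)(C)C)=C[C@H]2C1
F10 | step 11 | (5R,7R,10R)‑10‑(triethylsilyloxy)‑15‑norguaia‑1,11‑dien‑3‑one | C=C(C)[C@@H]1CC[C@@](C)(O[Si](CC)(CC)CC)C2=CC(=O)C[C@H]2C1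
F0 | step 18 | none | none
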